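The rate constants are made up; the result is computed.

Slowness opens this flask: L enters solution at no more than 0.976 min⁻¹ of its charge, while E is already being spent.

    E + J → E.J (k1 = 0.182 L mol⁻¹ s⁻¹)
    L ⇌ Q, rate k2*(cs2 - [Q]) while solid is left; crystals form when [Q] > cs2 (cs2 = 0.12 M, k2 = 0.0271 s⁻¹)
    Q + E → Q.E (k3 = 0.259 L mol⁻¹ s⁻¹)
    E → D (k4 = 0.00926 s⁻¹)

L 0.20 M; E 0.400 M; J 0.100 M; time 1.5 min

- how much Q.E there is at 1.5 min, in percent of the L charged
- concentration of Q in solution at 1.5 min, in percent of saturation

The decision for the next run is whether to leave the flask past 1.5 min, and it hangs on what the remaining E does once Q stands in solution. Apart from J, E has two fates: Q takes it in step 3, and step 4 turns it into D. The even point is the amount of Q at which these two claims on E are equal, k4 over k3, here 17.9% of the L charged. Its share rule, a selectivity, says that at any moment Q captures Q/(Q + even point) of the E going to these two fates. The even point lies lower than the solubility, so dissolved Q can pass it.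

For the end state, this reckoning lets J take its whole charge, which leaves E worth 150% of the L charged. If Q averages about the even point, that E splits evenly, and Q.E stops near a ceiling: 75.0%. The reckoning goes no further, so it gives no figure for the asked time and none for saturation.

The forecast puts y at 61.5% and Q at 57% of saturation, from a stepwise integration in which “so solid remains throughout”.

The flask gives 61.6% of Q.E and Q at 57.0% of saturation. At that time E stands at 11.4% of its charge and Q at 34.2% of the L charged. At that Q the share rule gives about 65.7% of further E to Q, an estimate worth about 15 percentage points more Q.E. The neighbour flask read at 2.5 min holds 72.7% of the L charged as Q.E, with E at 2.34% of its charge and Q at 27.3% of the L charged. The same rule promises about 2.8 points more, and the flask left until 15.0 min reads 75.4%.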